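**Plan**

1. Retrosynthesis: after the silyl and methoxymethyl ethers are removed, ring A is cut at C5–C6, C7–C8 and C4a–C5. This leaves ring C intact, with C2, ring B and a diazoacetyl group on C8a, and a geranyl-substituted siloxyalkyne that supplies C6 and C7.
2. Enabling feature: ring A is a phloroglucinol with geranyl on C6 between the oxygenated C5 and C7, and hydrogen on C8. C6–C7 maps onto an ynol ether, C5 onto a ketene carbon, C8 onto a diazo carbon, and C8a=C4a onto the enol-ether double bond of a 2,3-dihydropyran-4-one.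
3. Further cuts: the diazoketone at CO–CHN2 (acid plus diazomethane); ring C at O1–C8a and C2–C3 (aryl aldehyde plus the bis-silyl dienol ether of ethyl 2,4-dioxopentanoate); the alkyne at O–Si, C–O and the geranyl–alkyne bond.
4. Forward order: ring B is bought; ring C is made first (step 3); the geranyl chain is joined to a two-carbon alkyne unit (steps 6 and 7); ring A is formed last on ring C (step 8); two deprotections follow.
5. Stereochemistry: the only stereocentre, C2 (S), is set in step 3 by a Ti(OiPr)4/(S)-BINOL catalyst and then meets only neutral, buffered or mildly acidic conditions. The E alkene of the side chain is bought with geranyl bromide.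

Key step: step 8

Abbreviations: Ar = 3-methoxy-4,5-bis(methoxymethoxy)phenyl; geranyl = (2E)-3,7-dimethylocta-2,6-dien-1-yl; atom labels C2, C4a, C5 to C8a are those of the flavanone.

Remark: the Ti(OiPr)4/(S)-BINOL catalyst is assumed to direct the diene to the Si face of the aryl aldehyde, as it does with related bis(silyloxy)dienes; were the opposite sense found, (R)-BINOL would be used.

**Route**

Step 1
Reactants: 1 3,4-dihydroxy-5-methoxybenzaldehyde
Product: 2 3-methoxy-4,5-bis(methoxymethoxy)benzaldehyde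
Conditions: MeOCH2Cl, i-Pr2NEt, CH2Cl2, 0 °C → rt
Reagents that add atoms: chloromethyl methyl ether, COCCl
Why: Double O-alkylation of the phenols under amine base (methoxymethyl ether formation) masks ring B with groups that should withstand organometallic bases, diazomethane, light and fluoride.

Step 2
Reactants: 3 ethyl 2,4-dioxopentanoate
Product: 4 ethyl (2Z)-2,4-bis(trimethylsilyloxy)penta-2,4-dienoate
Conditions: Me3SiOTf (2.2 equiv), Et3N, Et2O, 0 °C; used crude
Reagents that add atoms: trimethylsilyl triflate, C[Si](C)(C)OS(=O)(=O)C(F)(F)F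
Why: Soft enolisation with Me3SiOTf/Et3N silylates both the chelated enol and the methyl ketone (silyl enol ether formation), and either order of silylation leads to the same 1,3-bis(silyloxy)diene, whose terminal CH2 is the nucleophilic carbon.

Step 3
Reactants: 2 3-methoxy-4,5-bis(methoxymethoxy)benzaldehyde; 4 ethyl (2Z)-2,4-bis(trimethylsilyloxy)penta-2,4-dienoate
Product: 6 ethyl (2S)-2-[3-methoxy-4,5-bis(methoxymethoxy)phenyl]-4-oxo-3,4-dihydro-2H-pyran-6-carboxylate, via silylated aldol adduct 5 (not isolated)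
Conditions: Ti(OiPr)4/(S)-BINOL (1:1, 10 mol%), 4 Å MS, THF, −78 °C → rt; then CF3CO2H (cat.), CH2Cl2, 0 °C
Reagents that add atoms: none
Why: A titanium–BINOL-catalysed vinylogous Mukaiyama aldol addition (a stepwise hetero-Diels–Alder reaction) joins the terminal CH2 of 4 to the aldehyde, the (S)-BINOL complex being expected to expose the Si face so that C2 becomes S, and catalytic acid then closes ring C by oxa-Michael addition to the β-silyloxy enone with loss of hexamethyldisiloxane, briefly enough to spare the aryl methoxymethyl ethers.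

Step 4
Reactants: 6 ethyl (2S)-2-[3-methoxy-4,5-bis(methoxymethoxy)phenyl]-4-oxo-3,4-dihydro-2H-pyran-6-carboxylate
Product: 8 (2S)-2-[3-methoxy-4,5-bis(methoxymethoxy)phenyl]-4-oxo-3,4-dihydro-2H-pyran-6-carboxylic acid, via trimethylstannyl ester 7 (not isolated)
Conditions: Me3SnOH, ClCH2CH2Cl, 70 °C; brief wash with cold dilute aq. HCl
Reagents that add atoms: trimethyltin hydroxide, C[Sn](C)(C)O
Why: Me3SnOH cleaves the activated ethyl ester through a tin carboxylate under essentially neutral conditions (mild ester hydrolysis), which avoids the hydroxide-induced enolisation at C3 and E1cB opening of ring C that would racemise C2.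

Step 5
Reactants: 8 (2S)-2-[3-methoxy-4,5-bis(methoxymethoxy)phenyl]-4-oxo-3,4-dihydro-2H-pyran-6-carboxylic acid
Product: 10 (2S)-6-(2-diazoacetyl)-2-[3-methoxy-4,5-bis(methoxymethoxy)phenyl]-2,3-dihydro-4H-pyran-4-one, via mixed carbonic anhydride 9 (not isolated)
Conditions: i-BuOCOCl, N-methylmorpholine, THF, −20 °C; then CH2N2, Et2O, −20 → 0 °C
Reagents that add atoms: diazomethane, C=[N+]=[N-]
Why: Acylation of diazomethane by the mixed carbonic anhydride (first stage of the Arndt–Eistert sequence) forms the diazoketone without acid, so the methoxymethyl ethers and C2 are safe, and substitution at the activated acyl carbon at low temperature should outrun dipolar cycloaddition to the trisubstituted, oxygen-bearing C=C bond.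

Step 6
Reactants: 11 geranyl bromide
Product: 12 (4E)-5,9-dimethyldeca-4,8-dien-1-yne
Conditions: HC≡CMgBr (3 equiv), CuCl (cat.), THF, 0 °C → rt
Reagents that add atoms: ethynylmagnesium bromide (HC≡CMgBr), C#C[Mg]Br
Why: CuCl-catalysed cross-coupling of an alkynyl Grignard reagent with a primary allylic bromide (SN2 at the unhindered carbon) gives the skipped enyne with the E alkene intact, and the excess of reagent suppresses a second alkylation.

Step 7
Reactants: 12 (4E)-5,9-dimethyldeca-4,8-dien-1-yne
Product: 15 (4E)-5,9-dimethyl-1-(triisopropylsilyloxy)deca-4,8-dien-1-yne, via lithium acetylide 13 (not isolated), via lithium ynolate 14 (not isolated)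
Conditions: LiN(SiMe3)2, THF, −78 °C; t-BuOOLi (from t-BuOOH and LiN(SiMe3)2), −78 → 0 °C; i-Pr3SiOTf, −78 °C; NaHCO3 work-up
Reagents that add atoms: tert-butyl hydroperoxide, CC(C)(C)OO; triisopropylsilyl triflate, CC(C)[Si](OS(=O)(=O)C(F)(F)F)(C(C)C)C(C)C
Why: Electrophilic oxygenation of the lithium acetylide by t-BuOOLi gives the lithium ynolate, which the bulky silyl triflate captures on oxygen (ynolate O-silylation) to give an isolable ynol silyl ether, while LiN(SiMe3)2 is too weak a base to isomerise the skipped enyne.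

Step 8
Reactants: 10 (2S)-6-(2-diazoacetyl)-2-[3-methoxy-4,5-bis(methoxymethoxy)phenyl]-2,3-dihydro-4H-pyran-4-one; 15 (4E)-5,9-dimethyl-1-(triisopropylsilyloxy)deca-4,8-dien-1-yne
Product: 20 (2S)-6-geranyl-5-hydroxy-2-[3-methoxy-4,5-bis(methoxymethoxy)phenyl]-7-(triisopropylsilyloxy)-2,3-dihydro-4H-chromen-4-one, via vinylketene 16 (not isolated), via 4-vinylcyclobutenone 17 (not isolated), via dienylketene 18 (not isolated), via cyclohexa-2,4-dienone 19 (not isolated)
Conditions: 15 (1.5 equiv), hν (440 nm LED), ClCH2CH2Cl, 25 °C; then 80 °C in the dark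
Reagents that add atoms: none
Why: Blue light expels N2 from 10 and the pyranone carbon that becomes C8a migrates in a Wolff rearrangement to give vinylketene 16, whose ketene carbon (future C5) is attacked by the geranyl-bearing, oxygen-remote carbon of ynol ether 15 in a regiospecific [2+2] cycloaddition that forms C5–C6 and C7–C8 and gives cyclobutenone 17. At 80 °C 17 opens by conrotatory four-electron electrocyclic cleavage to dienylketene 18, which closes ring A by a disrotatory six-electron electrocyclisation between the ketene carbon and C4a (the α-carbon of the ring C enone) and then tautomerises from dienone 19 to the phenol, so that ring A is formed already aromatic. This is the Danheiser benzannulation in its photochemical diazoketone form with a siloxyalkyne, and the closest known cases are cycloalkenyl, aryl and heteroaryl diazomethyl ketones. No stereocentre is created, because the sp3 carbons of 17 and 19 return to sp2, and C2 is a remote saturated spectator that meets neither acid nor base. The step needs regioselectivity (geranyl at C6 and not C8), which the polarisation of the ynol ether secures, and chemoselectivity for the alkyne over the two trisubstituted alkenes of the side chain and over photoreactions of the enone, which the far higher ketenophilicity of the siloxyalkyne and the use of visible light absorbed only by the diazoketone should secure. The new C5 phenol is chelated to the C4 carbonyl and flanked by the geranyl group, which should suppress its acylation by ketene intermediates.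

Step 9
Reactants: 20 (2S)-6-geranyl-5-hydroxy-2-[3-methoxy-4,5-bis(methoxymethoxy)phenyl]-7-(triisopropylsilyloxy)-2,3-dihydro-4H-chromen-4-one
Product: 21 (2S)-6-geranyl-5,7-dihydroxy-2-[3-methoxy-4,5-bis(methoxymethoxy)phenyl]-2,3-dihydro-4H-chromen-4-one
Conditions: Bu4NF, AcOH (1:1), THF, 0 °C
Reagents that add atoms: none
Why: Fluoride-induced cleavage of the aryl silyl ether (desilylation) frees the C7 phenol, and the acetic acid buffer keeps the phenoxide protonated so that retro-oxa-Michael opening of ring C and loss of configuration at C2 are avoided.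

Step 10
Reactants: 21 (2S)-6-geranyl-5,7-dihydroxy-2-[3-methoxy-4,5-bis(methoxymethoxy)phenyl]-2,3-dihydro-4H-chromen-4-one
Product: 22 (2S)-2-(3,4-dihydroxy-5-methoxyphenyl)-6-geranyl-5,7-dihydroxy-2,3-dihydro-4H-chromen-4-one (CNP0110161.1)
Conditions: HCl (3 M aq.), MeOH, 40 °C, argon
Reagents that add atoms: none
Why: Acid-catalysed transacetalisation of the two methoxymethyl ethers to methanol (acetal cleavage) frees the ring B diol under conditions in which the flavanone C2 is configurationally stable and which should be mild enough to leave the geranyl alkenes uncyclised.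

**Compound list**

1 | 3,4-dihydroxy-5-methoxybenzaldehyde | COc1cc(C=O)cc(O)c1O | starting material
2 | 3-methoxy-4,5-bis(methoxymethoxy)benzaldehyde | COCOc1cc(C=O)cc(OC)c1OCOC | intermediate
3 | ethyl 2,4-dioxopentanoate | CCOC(=O)C(=O)CC(C)=O | starting material
4 | ethyl (2Z)-2,4-bis(trimethylsilyloxy)penta-2,4-dienoate | CCOC(=O)/C(O[Si](C)(C)C)=C/C(=C)O[Si](C)(C)C | intermediate
5 | ethyl (2Z,6S)-6-[3-methoxy-4,5-bis(methoxymethoxy)phenyl]-4-oxo-2,6-bis(trimethylsilyloxy)hex-2-enoate | CCOC(=O)/C(O[Si](C)(C)C)=C/C(=O)C[C@H](O[Si](C)(C)C)c1cc(OC)c(OCOC)c(OCOC)c1 | intermediate (not isolated)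
6 | ethyl (2S)-2-[3-methoxy-4,5-bis(methoxymethoxy)phenyl]-4-oxo-3,4-dihydro-2H-pyran-6-carboxylate | CCOC(=O)C1=CC(=O)C[C@@H](c2cc(OC)c(OCOC)c(OCOC)c2)O1 | intermediate
7 | trimethylstannyl (2S)-2-[3-methoxy-4,5-bis(methoxymethoxy)phenyl]-4-oxo-3,4-dihydro-2H-pyran-6-carboxylate | C[Sn](C)(C)OC(=O)C1=CC(=O)C[C@@H](c2cc(OC)c(OCOC)c(OCOC)c2)O1 | intermediate (not isolated)
8 | (2S)-2-[3-methoxy-4,5-bis(methoxymethoxy)phenyl]-4-oxo-3,4-dihydro-2H-pyran-6-carboxylic acid | OC(=O)C1=CC(=O)C[C@@H](c2cc(OC)c(OCOC)c(OCOC)c2)O1 | intermediate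
9 | isobutyl carbonic anhydride of acid 8 | CC(C)COC(=O)OC(=O)C1=CC(=O)C[C@@H](c2cc(OC)c(OCOC)c(OCOC)c2)O1 | intermediate (not isolated)
10 | (2S)-6-(2-diazoacetyl)-2-[3-methoxy-4,5-bis(methoxymethoxy)phenyl]-2,3-dihydro-4H-pyran-4-one | [N-]=[N+]=CC(=O)C1=CC(=O)C[C@@H](c2cc(OC)c(OCOC)c(OCOC)c2)O1 | intermediate
11 | geranyl bromide, (2E)-1-bromo-3,7-dimethylocta-2,6-diene | CC(C)=CCC/C(C)=C/CBr | starting material
12 | (4E)-5,9-dimethyldeca-4,8-dien-1-yne | CC(C)=CCC/C(C)=C/CC#C | intermediate
13 | lithium (4E)-5,9-dimethyldeca-4,8-dien-1-yn-1-ide | CC(C)=CCC/C(C)=C/CC#C[Li] | intermediate (not isolated)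
14 | lithium (4E)-5,9-dimethyldeca-4,8-dien-1-yn-1-olate | CC(C)=CCC/C(C)=C/CC#C[O-].[Li+] | intermediate (not isolated)
15 | (4E)-5,9-dimethyl-1-(triisopropylsilyloxy)deca-4,8-dien-1-yne | CC(C)=CCC/C(C)=C/CC#CO[Si](C(C)C)(C(C)C)C(C)C | intermediate
16 | [(2S)-2-[3-methoxy-4,5-bis(methoxymethoxy)phenyl]-4-oxo-3,4-dihydro-2H-pyran-6-yl]ketene | O=C=CC1=CC(=O)C[C@@H](c2cc(OC)c(OCOC)c(OCOC)c2)O1 | intermediate (not isolated)
17 | 2-geranyl-4-[(2S)-2-[3-methoxy-4,5-bis(methoxymethoxy)phenyl]-4-oxo-3,4-dihydro-2H-pyran-6-yl]-3-(triisopropylsilyloxy)cyclobut-2-en-1-one (both C4 epimers) | O=C1C(C/C=C(\C)CCC=C(C)C)=C(O[Si](C(C)C)(C(C)C)C(C)C)C1C3=CC(=O)C[C@@H](c2cc(OC)c(OCOC)c(OCOC)c2)O3 | intermediate (not isolated)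
18 | (3E)-2-geranyl-4-[(2S)-2-[3-methoxy-4,5-bis(methoxymethoxy)phenyl]-4-oxo-3,4-dihydro-2H-pyran-6-yl]-3-(triisopropylsilyloxy)buta-1,3-dien-1-one | O=C=C(C/C=C(\C)CCC=C(C)C)/C(O[Si](C(C)C)(C(C)C)C(C)C)=C\C1=CC(=O)C[C@@H](c2cc(OC)c(OCOC)c(OCOC)c2)O1 | intermediate (not isolated)
19 | (2S)-6-geranyl-2-[3-methoxy-4,5-bis(methoxymethoxy)phenyl]-7-(triisopropylsilyloxy)-2,3-dihydro-4aH-chromene-4,5-dione (C4a unassigned) | O=C1C(C/C=C(\C)CCC=C(C)C)=C(O[Si](C(C)C)(C(C)C)C(C)C)C=C2O[C@H](c3cc(OC)c(OCOC)c(OCOC)c3)CC(=O)C12 | intermediate (not isolated)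
20 | (2S)-6-geranyl-5-hydroxy-2-[3-methoxy-4,5-bis(methoxymethoxy)phenyl]-7-(triisopropylsilyloxy)-2,3-dihydro-4H-chromen-4-one | COc1cc([C@@H]2CC(=O)c3c(cc(O[Si](C(C)C)(C(C)C)C(C)C)c(C/C=C(\C)CCC=C(C)C)c3O)O2)cc(OCOC)c1OCOC | intermediate
21 | (2S)-6-geranyl-5,7-dihydroxy-2-[3-methoxy-4,5-bis(methoxymethoxy)phenyl]-2,3-dihydro-4H-chromen-4-one | COc1cc([C@@H]2CC(=O)c3c(cc(O)c(C/C=C(\C)CCC=C(C)C)c3O)O2)cc(OCOC)c1OCOC | intermediate
22 | (2S)-2-(3,4-dihydroxy-5-methoxyphenyl)-6-[(2E)-3,7-dimethylocta-2,6-dien-1-yl]-5,7-dihydroxy-2,3-dihydro-4H-chromen-4-one | COc1cc([C@@H]2CC(=O)c3c(cc(O)c(C/C=C(\C)CCC=C(C)C)c3O)O2)cc(O)c1O | target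

**Step count and risks**

Total: 10 steps. Longest linear sequence: 7 steps (1, 3, 4, 5, 8, 9, 10).

Steps most likely to fail:

1. Step 8. The short-lived ketene may be captured incompletely by the alkyne, so that it dimerises, or irradiation may divert the diazoketone or the ring C enone into other photoreactions before the Wolff shift. The fallback makes the same ketene without light. It sets out from 10: a silver-catalysed Wolff rearrangement in water (PhCO2Ag, Et3N, THF/H2O, dark; Arndt–Eistert homologation) should give 2-[(2S)-2-Ar-4-oxo-3,4-dihydro-2H-pyran-6-yl]acetic acid F1. Treatment with 1-chloro-N,N,2-trimethylprop-1-en-1-amine in CH2Cl2 at 0 °C should convert it under neutral conditions into the acid chloride F2. Slow addition of F2 to 15 and i-Pr2NEt in toluene at 80 °C should generate vinylketene 16 by dehydrochlorination, which enters the same thermal [2+2], ring-opening and electrocyclisation sequence and returns to the route at 20.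

2. Step 3. The ester-deactivated diene may add sluggishly, or the catalyst may give poor facial selectivity with it. The fallback sets the stereocentre with a stoichiometric reagent and builds the diketo ester afterwards. It sets out from 2: Brown allylboration with (−)-B-methallyldiisopinocampheylborane (from (+)-α-pinene; Et2O, −78 °C, then NaOH/H2O2) should attack the Si face and give (1S)-1-Ar-3-methylbut-3-en-1-ol F3. Lemieux–Johnson cleavage (OsO4 cat., NaIO4, 2,6-lutidine, dioxane/H2O) should give (4S)-4-Ar-4-hydroxybutan-2-one F4. Claisen condensation of its dianion with diethyl oxalate (LiN(SiMe3)2, 3 equiv, THF, −78 °C) should give ethyl (6S)-6-Ar-6-hydroxy-2,4-dioxohexanoate F5. Catalytic CF3CO2H in CH2Cl2 should cyclise and dehydrate it, returning to the route at 6.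

3. Step 5. Diazomethane may add as a dipole across the electron-poor C=C bond of the enone instead of, or after, acyl substitution. The fallback installs the diazo group by diazo transfer and uses no diazomethane. It sets out from 8: Steglich thioesterification (EtSH, N,N'-dicyclohexylcarbodiimide, DMAP cat., CH2Cl2) should give the S-ethyl thioester F6. Fukuyama coupling (MeZnI, PdCl2(PPh3)2 cat., toluene, rt) should give (2S)-6-acetyl-2-Ar-2,3-dihydro-4H-pyran-4-one F7, leaving the ring ketone untouched. Kinetic deprotonation of the acetyl methyl group (LiN(SiMe3)2, THF, −78 °C) and trapping with CF3CO2CH2CF3 should give the trifluoroacetylated diketone F8, which is not isolated. Detrifluoroacetylative diazo transfer (MeSO2N3, Et3N, H2O, MeCN) returns to the route at 10.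

**Further compounds**

F1 | step 8 | 2-[(2S)-2-[3-methoxy-4,5-bis(methoxymethoxy)phenyl]-4-oxo-3,4-dihydro-2H-pyran-6-yl]acetic acid | OC(=O)CC1=CC(=O)C[C@@H](c2cc(OC)c(OCOC)c(OCOC)c2)O1
F2 | step 8 | 2-[(2S)-2-[3-methoxy-4,5-bis(methoxymethoxy)phenyl]-4-oxo-3,4-dihydro-2H-pyran-6-yl]acetyl chloride | ClC(=O)CC1=CC(=O)C[C@@H](c2cc(OC)c(OCOC)c(OCOC)c2)O1
F3 | step 3 | (1S)-1-[3-methoxy-4,5-bis(methoxymethoxy)phenyl]-3-methylbut-3-en-1-ol | CC(=C)C[C@H](O)c1cc(OC)c(OCOC)c(OCOC)c1
F4 | step 3 | (4S)-4-hydroxy-4-[3-methoxy-4,5-bis(methoxymethoxy)phenyl]butan-2-one | CC(=O)C[C@H](O)c1cc(OC)c(OCOC)c(OCOC)c1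
F5 | step 3 | ethyl (6S)-6-hydroxy-6-[3-methoxy-4,5-bis(methoxymethoxy)phenyl]-2,4-dioxohexanoate | CCOC(=O)C(=O)CC(=O)C[C@H](O)c1cc(OC)c(OCOC)c(OCOC)c1
F6 | step 5 | S-ethyl (2S)-2-[3-methoxy-4,5-bis(methoxymethoxy)phenyl]-4-oxo-3,4-dihydro-2H-pyran-6-carbothioate | CCSC(=O)C1=CC(=O)C[C@@H](c2cc(OC)c(OCOC)c(OCOC)c2)O1
F7 | step 5 | (2S)-6-acetyl-2-[3-methoxy-4,5-bis(methoxymethoxy)phenyl]-2,3-dihydro-4H-pyran-4-one | CC(=O)C1=CC(=O)C[C@@H](c2cc(OC)c(OCOC)c(OCOC)c2)O1
F8 | step 5 | (2S)-2-[3-methoxy-4,5-bis(methoxymethoxy)phenyl]-6-(4,4,4-trifluoro-3-oxobutanoyl)-2,3-dihydro-4H-pyran-4-one | O=C(CC(=O)C1=CC(=O)C[C@@H](c2cc(OC)c(OCOC)c(OCOC)c2)O1)C(F)(F)F
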